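Atom numbers: ring A (five-membered) = C1 (quaternary, methyl), C2, C3, C4 (OH, isopropyl), C5 (H). Ring B (seven-membered) = C1, C5, C6 (anisoyloxy), C7, C8 (methyl)=C9, C10 (acetoxy).
Retrosynthesis: cut the two ester C–O bonds. Trace C10–OH and C8=C9 back to a C10 ketone, and C6–OH back to a C6 ketone. Move the C5–C1 bond back to C6–C1, cut C4–isopropyl, and open the resulting octalenedione at the two Robinson bonds (C1–C2 and C5=C6).
Enabling feature: the oxygen-bearing C6 and the quaternary C1 both sit on C5, next to the C4 carbinol. A C6 ketone with C1 on C5 is the product pattern of a semipinacol shift in a decalin that carries OH on C6 and a leaving group on C5, which is the diol of a Robinson enone.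
Forward: ring B is bought as a six-membered 1,3-dione. Ring A is closed as a six-membered ring by asymmetric Robinson annulation. One 1,2-shift then turns the 6/6 decalin into the 5/7 hydroazulene, and the C8=C9/C10 unit and the esters follow.
Stereochemistry: C1 comes from the prolinamide-catalysed aldol. C4 comes from axial addition anti to the methyl group. The C5 and C6 hydroxyls come from OH-directed osmylation, and C5 is then set by inversion in the shift. C6 comes from OH-directed hydride delivery, and C10 from peripheral attack of a bulky hydride.

Key step: step 8

Remark: C8 is formed in step 2 as a mixture of epimers that is carried on unseparated. Names and SMILES leave C8 open from 4 to 15, because it becomes sp2 in step 12.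

Step 1
Reactants: 1 5-methylcyclohexane-1,3-dione
Product: 2 2,5-dimethylcyclohexane-1,3-dione
Conditions: MeI, KOH, H2O/dioxane, reflux
Reagents that add atoms: methyl iodide (CI)
Why: C-alkylation of the stabilised enolate of a cyclic 1,3-dione with methyl iodide in aqueous base is the standard entry to 2-methyl-1,3-diones, and no stereocentre of consequence is formed.

Step 2
Reactants: 2 2,5-dimethylcyclohexane-1,3-dione; 3 methyl vinyl ketone
Product: 4 2,5-dimethyl-2-(3-oxobutyl)cyclohexane-1,3-dione
Conditions: Et3N (cat.), neat, rt
Reagents that add atoms: none
Why: Base-catalysed Michael addition of the 2-substituted 1,3-dione to the enone forms the C1–C2 bond and makes C1 quaternary but still prochiral (the two ring carbonyls are enantiotopic), while its relation to C8 is not controlled and does not matter.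

Step 3
Reactants: 4 triketone
Product: 5 (8aS)-3,8a-dimethyl-3,4,8,8a-tetrahydronaphthalene-1,6(2H,7H)-dione
Conditions: (S)-N-[(Sa)-2'-(4-toluenesulfonamido)-1,1'-binaphthyl-2-yl]pyrrolidine-2-carboxamide (2 mol %), PhCO2H (1 mol %), neat, rt
Reagents that add atoms: none
Why: In this Hajos–Parrish–Eder–Sauer–Wiechert reaction (enamine aldol condensation), the (S)-prolinamide enamine of the side-chain ketone attacks one of the two enantiotopic ring carbonyls under hydrogen-bond control, which closes ring A as a six-membered ring and fixes C1 as S.

Step 4
Reactants: 5 enedione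
Product: 6 enone ketal (C10 ketone as 1,3-dioxolane)
Conditions: ethylene glycol, p-TsOH·H2O, 4 Å molecular sieves, rt
Reagents that add atoms: ethylene glycol (OCCO)
Why: In this chemoselective acid-catalysed ketalisation the saturated C10 ketone reacts while the conjugated C4 carbonyl is deactivated, as is usual for bicyclic enediones of this type.

Step 5
Reactants: 6 enone ketal
Product: 7 tertiary allylic alcohol (isopropyl and OH on C4, OH cis to the C1 methyl group)
Conditions: i-PrMgCl, LaCl3·2LiCl, THF, 0 °C; aq. work-up
Reagents that add atoms: isopropylmagnesium chloride (CC(C)[Mg]Cl)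
Why: The lanthanum-assisted Grignard 1,2-addition suppresses enolisation, reduction and conjugate addition, and the nucleophile should take the stereoelectronically preferred axial path on the face opposite the axial C1 methyl group (the face that hydride also uses in such octalenones), so the C4 hydroxyl ends cis to the methyl group (4R).

Step 6
Reactants: 7 tertiary allylic alcohol
Product: 9 cis-decalin 4,5,6-triol ketal, via osmate ester 8 (not isolated)
Conditions: OsO4 (1 equiv), TMEDA, CH2Cl2, −78 °C; then aq. Na2SO3, THF, reflux
Reagents that add atoms: osmium tetroxide (O=[Os](=O)(=O)=O)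
Why: In this hydrogen-bond-directed syn-dihydroxylation the OsO4–TMEDA complex is held by the C4 hydroxyl and adds suprafacially to the alkene face cis to it, the other face being screened by the isopropyl group, which sets C5 (S) and C6 (R) with both new hydroxyls cis to C4–OH and to the C1 methyl group.

Step 7
Reactants: 9 triol ketal
Product: 10 C5 monomesylate of 9
Conditions: MsCl, Et3N, CH2Cl2, −10 °C
Reagents that add atoms: methanesulfonyl chloride (CS(=O)(=O)Cl)
Why: Sulfonylation through sulfene takes only the single secondary hydroxyl (equatorial C5–OH), the two tertiary hydroxyls stay free, and no stereocentre is touched.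

Step 8
Reactants: 10 C5 monomesylate
Product: 11 trans-fused hydroazulenone (C6 ketone, C4 tertiary alcohol, C10 dioxolane)
Conditions: KOt-Bu (1.05 equiv), THF/t-BuOH, 0 °C
Reagents that add atoms: none
Why: Deprotonation of the angular C6 hydroxyl starts a concerted semipinacol 1,2-shift: in the chair–chair conformer with equatorial isopropyl and equatorial mesylate the C6–C1 bond lies antiperiplanar to the C5–O bond, so C1 moves from C6 to C5 as mesylate leaves and C6 becomes the ketone. The closest known reaction type is the base-induced rearrangement of decalin cis-1,2-diol monosulfonates to hydroazulenones. No ring is closed from an open chain end; through one three-centre transition state ring A contracts from six to five members (C6 leaves it) and ring B grows from six to seven members (C5 is inserted between C6 and C1). C5 is the only new stereocentre and is set by inversion at the mesylate carbon with retention at the migrating C1, so the mesylate cis to the C1 methyl group gives H-5 trans to it, which is the trans ring fusion, while C1 and C4 are untouched. The step needs migration of C1 (push from O6) and not of C3 (push from O4, whose C4–C3 bond is also antiperiplanar), and it needs no epoxide formation; the fully substituted C1 is by far the better migrating group than the primary C3, and both hydroxyls are cis to the mesylate and cannot displace it from the back. The one equivalent of base is used up as KOMs forms, which should protect the β-hydroxy ketone from retro-aldol cleavage.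

Step 9
Reactants: 11 hydroazulenone
Product: 12 4,6-diol (C6–OH trans to C4–OH, cis to H-5)
Conditions: Me4NBH(OAc)3, MeCN/AcOH, −20 °C
Reagents that add atoms: none
Why: In this Evans–Saksena reduction, exchange of an acetate for the C4 hydroxyl ties the borohydride to the face of that hydroxyl and hydride is delivered within the complex to C6 through a six-membered chair, which gives the 1,3-anti diol (6S) and leaves the ketal untouched.

Step 10
Reactants: 12 4,6-diol; 13 4-methoxybenzoyl chloride
Product: 14 C6 4-methoxybenzoate of 12
Conditions: Et3N, 4-(dimethylamino)pyridine, CH2Cl2, 40 °C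
Reagents that add atoms: none
Why: Acylation under nucleophilic catalysis takes only the secondary C6 hydroxyl, because the tertiary C4 hydroxyl next to the isopropyl group is too hindered.

Step 11
Reactants: 14 C6 4-methoxybenzoate
Product: 15 keto ester (free C10 ketone)
Conditions: pyridinium p-toluenesulfonate (cat.), acetone/H2O, 55 °C
Reagents that add atoms: water (O)
Why: Mild acid-catalysed ketal hydrolysis frees the C10 ketone, and the weak acid should neither ionise the tertiary alcohol nor cleave the aryl ester.

Step 12
Reactants: 15 keto ester
Product: 16 enone ester (C8=C9 conjugated with the C10 ketone)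
Conditions: IBX, DMSO, 70 °C
Reagents that add atoms: none
Why: In this IBX-mediated dehydrogenation of a ketone, C10 can enolise only toward C9 because C1 is quaternary, so the alkene can form only between C9 and C8, which also removes the open C8 stereocentre.

Step 13
Reactants: 16 enone ester
Product: 17 allylic alcohol (C10–OH trans to the C1 methyl group)
Conditions: LiBH(s-Bu)3, THF, −78 °C; then H2O
Reagents that add atoms: none
Why: In this 1,2-reduction of a β,β-disubstituted enone by a bulky borohydride, conjugate reduction is blocked by the C8 methyl group. The reagent should come in along the ring periphery on the face of the C1 methyl group, because the inner axial-type path on the other face runs against H-5 and the C6 acyloxy group, and this gives the pseudoaxial C10 alcohol trans to the methyl group (10R), just as this reagent gives axial alcohols from ketones next to a fully substituted carbon.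

Step 14
Reactants: 17 allylic alcohol
Product: 18 target, (1S,4R,5S,6S,10R)-10-acetoxy-4-hydroxy-6-(4-methoxybenzoyloxy)dauc-8-ene
Conditions: Ac2O, pyridine, 4-(dimethylamino)pyridine (cat.), CH2Cl2, rt
Reagents that add atoms: acetic anhydride (CC(=O)OC(C)=O)
Why: Standard acetylation takes the secondary allylic C10 hydroxyl with retention, while the tertiary C4 hydroxyl stays free under these mild conditions.

Compound list
1 | 5-methylcyclohexane-1,3-dione | CC1CC(=O)CC(=O)C1 | starting material
2 | 2,5-dimethylcyclohexane-1,3-dione | CC1CC(=O)C(C)C(=O)C1 | intermediate
3 | methyl vinyl ketone | CC(=O)C=C | starting material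
4 | 2,5-dimethyl-2-(3-oxobutyl)cyclohexane-1,3-dione (C8 open) | CC(=O)CCC1(C)C(=O)CC(C)CC1=O | intermediate
5 | (8aS)-3,8a-dimethyl-3,4,8,8a-tetrahydronaphthalene-1,6(2H,7H)-dione (1S; C8 open) | O=C1CC[C@@]2(C)C(=C1)CC(C)CC2=O | intermediate
6 | enone ketal, C10 ketone of 5 as 1,3-dioxolane (1S) | O=C1CC[C@@]2(C)C(=C1)CC(C)CC21OCCO1 | intermediate
7 | tertiary allylic alcohol, isopropyl and OH on C4, OH cis to the C1 methyl group (1S,4R) | CC(C)[C@]1(O)CC[C@@]2(C)C(=C1)CC(C)CC21OCCO1 | intermediate
8 | cyclic osmate ester of 7 across C5 and C6 (TMEDA chelate), oxygens cis to C4–OH | CC(C)[C@]1(O)CC[C@@]2(C)[C@]3(O[Os](=O)(=O)O[C@@H]13)CC(C)CC21OCCO1.CN(C)CCN(C)C | intermediate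
9 | cis-decalin triol ketal, OH on C4, C5 and C6 all cis to the C1 methyl group (1S,4R,5S,6R) | CC(C)[C@]1(O)CC[C@@]2(C)[C@@](O)([C@H]1O)CC(C)CC21OCCO1 | intermediate
10 | C5 monomesylate of 9 (1S,4R,5S,6R) | CC(C)[C@]1(O)CC[C@@]2(C)[C@@](O)([C@H]1OS(C)(=O)=O)CC(C)CC21OCCO1 | intermediate
11 | trans-fused hydroazulenone, C6 ketone, C4 tertiary alcohol, C10 dioxolane, H-5 trans to the C1 methyl group (1S,4R,5R) | O=C1CC(C)CC2(OCCO2)[C@@]3(C)CC[C@@](O)(C(C)C)[C@H]13 | intermediate
12 | 4,6-diol, C6–OH trans to C4–OH and cis to H-5 (1S,4R,5S,6S) | O[C@H]1CC(C)CC2(OCCO2)[C@@]3(C)CC[C@@](O)(C(C)C)[C@H]13 | intermediate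
13 | 4-methoxybenzoyl chloride | COc1ccc(cc1)C(Cl)=O | starting material
14 | C6 4-methoxybenzoate of 12 | COc1ccc(cc1)C(=O)O[C@H]1CC(C)CC2(OCCO2)[C@@]3(C)CC[C@@](O)(C(C)C)[C@H]13 | intermediate
15 | keto ester, free C10 ketone | COc1ccc(cc1)C(=O)O[C@H]1CC(C)CC(=O)[C@@]2(C)CC[C@@](O)(C(C)C)[C@H]12 | intermediate
16 | enone ester, C8=C9 conjugated with the C10 ketone | COc1ccc(cc1)C(=O)O[C@H]1CC(C)=CC(=O)[C@@]2(C)CC[C@@](O)(C(C)C)[C@H]12 | intermediate
17 | allylic alcohol, C10–OH trans to the C1 methyl group (10R) | COc1ccc(cc1)C(=O)O[C@H]1CC(C)=C[C@@H](O)[C@@]2(C)CC[C@@](O)(C(C)C)[C@H]12 | intermediate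
18 | target, (1S,4R,5S,6S,10R) | COc1ccc(cc1)C(=O)O[C@H]1CC(C)=C[C@@H](OC(C)=O)[C@@]2(C)CC[C@@](O)(C(C)C)[C@H]12 | target

Total step count: 14. Longest linear sequence: 14 steps (from 1).

Steps most likely to fail

1. Step 8 (key step). The C4–C3 bond may migrate under the push of the C4 alkoxide in place of the C6–C1 bond, or residual base may open the β-hydroxy ketone by retro-aldol cleavage. The fallback takes O4 out of play with a protecting group. It sets out from 7, which is silylated (TBSOTf, 2,6-lutidine) to the silyl ether F1. Osmylation (OsO4, pyridine; the isopropyl group still screens the other face) should give the 5,6-diol F2, and mesylation the monomesylate F3. KOt-Bu, with O6 as the only free hydroxyl, should give the silylated hydroazulenone F4. HF·pyridine removes the silyl group and the sequence comes back to the route at 11.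

2. Step 6. Facial selectivity at the hindered trisubstituted alkene may be poor, with osmylation on the face trans to C4–OH. In the fallback, C5 is set by equilibration instead of by the stereospecific shift. It sets out from 7. OsO4 (cat.) with N-methylmorpholine N-oxide is used without the directing amine, and the epimeric triol F5 (C5 and C6 hydroxyls trans to C4–OH, trans-decalin) is taken on deliberately. Its monomesylate F6 has an equatorial leaving group held antiperiplanar to C6–C1. KOt-Bu should give, by the same shift with inversion, the cis-fused ketone F7. DBU then equilibrates C5 through the enol to the trans-fused isomer, in which C6 is moved away from the isopropyl group and accepts a hydrogen bond from C4–OH. This comes back to the route at 11.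

3. Step 13. Hydride may be delivered to the wrong face of C10, or conjugate reduction may occur. The fallback replaces substrate control by catalyst control. It sets out from 16 and uses the Corey–Bakshi–Shibata reduction with (S)-2-methyl-CBS-oxazaborolidine and catecholborane in toluene at −78 °C. The fully substituted C1 acts as the large group, so hydride is delivered to the face required for 10R. The fallback comes back to the route at 17 without any new compound.

Further compounds
F1 | step 8 | tert-butyldimethylsilyl ether of 7 | CC(C)[C@]1(O[Si](C)(C)C(C)(C)C)CC[C@@]2(C)C(=C1)CC(C)CC21OCCO1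
F2 | step 8 | 5,6-diol of F1, both hydroxyls cis to the C1 methyl group | CC(C)[C@]1(O[Si](C)(C)C(C)(C)C)CC[C@@]2(C)[C@@](O)([C@H]1O)CC(C)CC21OCCO1
F3 | step 8 | C5 monomesylate of F2 | CC(C)[C@]1(O[Si](C)(C)C(C)(C)C)CC[C@@]2(C)[C@@](O)([C@H]1OS(C)(=O)=O)CC(C)CC21OCCO1
F4 | step 8 | C4 tert-butyldimethylsilyl ether of 11 | O=C1CC(C)CC2(OCCO2)[C@@]3(C)CC[C@@](O[Si](C)(C)C(C)(C)C)(C(C)C)[C@H]13
F5 | step 6 | trans-decalin triol ketal, C5 and C6 hydroxyls trans to C4–OH | CC(C)[C@]1(O)CC[C@@]2(C)[C@](O)([C@@H]1O)CC(C)CC21OCCO1
F6 | step 6 | C5 monomesylate of F5 | CC(C)[C@]1(O)CC[C@@]2(C)[C@](O)([C@@H]1OS(C)(=O)=O)CC(C)CC21OCCO1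
F7 | step 6 | cis-fused hydroazulenone, C5 epimer of 11 | O=C1CC(C)CC2(OCCO2)[C@@]3(C)CC[C@@](O)(C(C)C)[C@@H]13
F0 | step 13 | none | none
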